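**Remark on descriptors.** The spatial arrangement at C2 is the same from 5 to 13. Its CIP label is R while C3 is sp2 (6, 7, 8) and S once C3 is sp3 (9 to 13); the corresponding carbon of enamine 5 is S.

## Analysis of the target

Agecorynin E (13) is a flavanone. Ring A is a benzene with methoxy groups at C5, C6 and C7 and a hydrogen at C8. It is fused through C4a and C8a to ring C, which holds O1, C2, C3 and the C4 ketone. Ring B, a 4-hydroxy-3-methoxyphenyl group, sits on C2.

C2 is the only stereocentre (S). It is benzylic, bonded to O1 and beta to the C4 carbonyl, and this makes it fragile. Base enolises C3 and expels O1 (E1cB, retro-oxa-Michael), and the ring-opened 2'-hydroxychalcone recloses without control. Acid can ionise the C2–O1 bond, because ring B carries a para oxygen.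

Ring A is a very electron-rich tetraoxygenated arene with one free position (C8) that is open to electrophiles. The ring B phenol has to be masked during bond formation and released at the end without base. The difficulty is therefore not the skeleton but creating C2 enantioselectively and carrying it to a beta-aryloxy ketone without ever opening ring C.

The route rests on one feature. C2 lies between O1 and C3, and the two ring C bonds O1–C2 and C3–C4 both end on substituents of ring A that are ortho to each other (the oxygen on C8a and the carbon C4 on C4a). Ring C can therefore be assembled from a salicylaldehyde and the C2–C3 unit of an enal, whose carbonyl carbon becomes a removable substituent on C3.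

## Retrosynthetic reasoning

**13 back to 11.** The last operation should free the ring B phenol and leave C3 as a methylene under neutral conditions. The cut is therefore made at the C3–carboxyl bond and at both oxygen–benzyl bonds of keto ester 11. One hydrogenolysis should remove both benzyl groups, and the keto acid 12 then decarboxylates on its own. No base touches the finished flavanone.

**11 back to 8.** The C4 carbonyl is traced to the secondary alcohol 10, and its C4–O bond to the C3=C4 double bond of enoate 8. In 8, C4 is the beta carbon of an unsaturated ester, so a boron nucleophile adds there and not at C3; boronate 9 is then oxidised with retention. The forward steps have to hydrate the alkene with oxygen on C4 and hydrogen on C3 while the C3 ester enolate is quenched before it can expel O1.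

**8 back to 6.** The ester is the oxidised and benzylated form of the aldehyde in 6. The acid level (7) is needed so that the extra carbon can finally leave by decarboxylation. The benzyl ester is chosen so that this carbon and the ring B protecting group fall in the same step.

**6 back to 2 and 4.** This is the key disconnection. The bonds O1–C2 and C3–C4 are cut, which divides ring C into salicylaldehyde 2 (ring A with O1 and C4) and enal 4 (ring B, C2, C3 and the extra formyl carbon). Both bonds flank the stereocentre, so a chiral amine bound to 4 can set C2 as the ring forms. The forward reaction is a conjugate addition of the phenol followed by an intramolecular aldol condensation. No other pair of cuts turns both partners into simple aldehydes.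

**2 back to 1.** The aryl–formyl bond is cut. Phenol 1 is symmetric, its two free ring positions are equivalent and both are ortho to the hydroxyl, so formylation can give only one isomer.

**4 back to 3.** Only the benzyl–oxygen bond is cut. Enal 3 is commercial and already carries the E double bond, so the precursor is reached without any C–C bond formation of uncertain geometry.

## Alternatives that were turned down

**Alternative 1: acylation of ring A.**
- Disconnection: C4–C4a. The precursor is the beta-aryloxy acid A1, in which O1–C2 and the stereocentre already exist.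
- Forward key step: activation of the acid as a mixed anhydride and intramolecular Friedel–Crafts acylation ortho to the ether oxygen closes ring C to acetate A2; ester cleavage then gives 13.
- For it: the aryloxy ring derived from phenol 1 is symmetric, so only one ring closure is possible. The ketone appears directly at the right oxidation level and no sacrificial carbon is needed. On step count after ring closure it is stronger than the chosen route.
- Against it: C2 must be made beforehand as a secondary benzylic aryl ether by substitution at a carbon that ionises easily, since ring B is oxygenated. The strongly acidic acylation medium can ionise the same C–O bond or expel phenol 1 from A1 by beta-elimination. Removing the acetate needs a nucleophile or base on a finished flavanone, which is where racemisation through ring opening occurs.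
- Comparison: the chosen strategy spends more steps after ring closure. In return, C2 is created catalytically during ring formation from two achiral aldehydes, and every later intermediate is handled under neutral or weakly acidic conditions.

**Alternative 2: biomimetic construction of ring A.**
- Disconnection: C4a–C5. Ring A is made last, from dihydropyranone A3 with a methoxylated keto ester side chain.
- Forward key step: mild carbonate base generates an extended enolate; the ring carbon that becomes C4a acylates at the terminal ester, and loss of methoxide with tautomerisation gives the aromatic ring of A4.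
- For it: the 5,7-dioxygenated, 6-methoxylated pattern follows from the chain itself. The stereocentre is set early in a simple heterocycle. For congeners with free hydroxyls at C5 and C7 it would be the stronger plan.
- Against it: the target is methylated at all three ring A oxygens. A4 would need two O-methylations, and the one at the chelated C5 hydroxyl requires base and heat on a flavanone, which opens ring C. The tricarbonyl chain of A3 also needs several C–C bond formations of uncertain regiochemistry, so the linear sequence is long.
- Comparison: the chosen strategy buys ring A with its three methoxy groups in place (1) and so avoids the late methylation altogether.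

**Alternative 3: aryl ether formation at C8a.**
- Disconnection: O1–C8a. The precursor is bromo diol A5.
- Forward key step: copper-catalysed Ullmann-type etherification of the C2 hydroxyl with the aryl bromide closes ring C to chromanol A6; oxidation at C4 and debenzylation follow.
- For it: C2 is set in an open-chain benzylic alcohol by well-developed asymmetric carbonyl chemistry. The ring-closing bond is made at the aryl carbon and not at the stereocentre, so the configuration cannot be lost in that step. The C4 oxygen is already present. On stereochemical security it is stronger than the chosen route.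
- Against it: the aryl bromide is electron-rich and ortho-substituted, so the coupling needs heat and carbonate base on a substrate with two ionisable benzylic alcohols. A5 requires a regioselectively brominated, pentasubstituted ring A and two stereocentres, one of which is then oxidised away. The sequence is linear and longer.
- Comparison: the chosen strategy forms both ring C bonds and the stereocentre in one catalytic step from two aldehydes, each made in one step.

Key step: step 3

## Route

Step 1
Reactants: 1 3,4,5-trimethoxyphenol
Product: 2 6-hydroxy-2,3,4-trimethoxybenzaldehyde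
Conditions: MgCl2, Et3N, (CH2O)n, MeCN, reflux; aq. HCl work-up
Reagents that add atoms: paraformaldehyde (as formaldehyde), C=O
Why: Casnati–Skattebøl ortho-formylation: the magnesium phenoxide directs hydroxymethylation to the ortho carbon and hydride transfer to a second formaldehyde gives the aldehyde; the two ortho positions of 1 are equivalent, so only one regioisomer can form.

Step 2
Reactants: 3 (E)-3-(4-hydroxy-3-methoxyphenyl)prop-2-enal (coniferyl aldehyde)
Product: 4 (E)-3-(4-benzyloxy-3-methoxyphenyl)prop-2-enal
Conditions: BnBr, K2CO3, acetone, 50 °C
Reagents that add atoms: benzyl bromide, BrCc1ccccc1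
Why: Williamson etherification of an acidic, vinylogously activated phenol; the E double bond and the aldehyde are untouched, and the benzyl ether keeps the ring B oxygen from competing as a nucleophile in step 3.

Step 3
Reactants: 2 6-hydroxy-2,3,4-trimethoxybenzaldehyde; 4 (E)-3-(4-benzyloxy-3-methoxyphenyl)prop-2-enal (1.3 equiv)
Product: 6 (2R)-2-(4-benzyloxy-3-methoxyphenyl)-5,6,7-trimethoxy-2H-chromene-3-carbaldehyde, via oxa-Michael enamine adduct 5 (not isolated)
Conditions: (S)-2-[diphenyl(trimethylsilyloxy)methyl]pyrrolidine (20 mol%), 2-nitrobenzoic acid (20 mol%), 4 Å MS, toluene, rt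
Reagents that add atoms: none
Why: The amine condenses with 4 under acid co-catalysis to an E, s-trans unsaturated iminium ion, and the phenol of 2 adds to its beta carbon, forming O1–C2 and enamine 5. Enamine 5 then attacks the neighbouring aryl aldehyde carbon in an intramolecular aldol reaction that forms C3–C4; loss of water from the aldol iminium ion and hydrolysis release 6 and the amine. The closest known reaction type is the diarylprolinol silyl ether-catalysed domino oxa-Michael–aldol condensation of salicylaldehydes with beta-aryl enals to 2-aryl-2H-chromene-3-carbaldehydes. Ring C closes in the aldol step in a 6-(enolexo)-exo-trig mode, with the enamine double bond and the carbonyl oxygen both outside the new ring. C2 is the only new stereocentre and is controlled by the catalyst: the silyloxydiphenylmethyl group covers one face of the iminium ion, and on the usual shielding model the (S)-amine should give the 2R chromene, which has the arrangement of the 2S target; the antipodal amine is equally available should the sense prove opposite. The step needs enantioface selection and activation of the enal in preference to the aryl aldehyde; the aldehyde of 2 is hindered between OH and OMe, hydrogen-bonded and electron-rich, so the amine engages 4, and the ortho placement of OH and CHO in 2 makes the aldol intramolecular. The reversible oxa-Michael step is pulled forward by the dehydration, and 6 has no hydrogen on C3, so it cannot re-enter enamine chemistry and C2 stays fixed.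

Step 4
Reactants: 6 (2R)-2-(4-benzyloxy-3-methoxyphenyl)-5,6,7-trimethoxy-2H-chromene-3-carbaldehyde
Product: 7 (2R)-2-(4-benzyloxy-3-methoxyphenyl)-5,6,7-trimethoxy-2H-chromene-3-carboxylic acid
Conditions: NaClO2, NaH2PO4, 2-methyl-2-butene (large excess), t-BuOH/THF/H2O, 0 °C to rt
Reagents that add atoms: sodium chlorite, [Na+].[O-]Cl=O
Why: Pinnick oxidation of a conjugated aldehyde under weakly acidic buffer; the alkene scavenger removes hypochlorous acid before it can attack ring A, and C2 is not touched.

Step 5
Reactants: 7 (2R)-2-(4-benzyloxy-3-methoxyphenyl)-5,6,7-trimethoxy-2H-chromene-3-carboxylic acid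
Product: 8 benzyl (2R)-2-(4-benzyloxy-3-methoxyphenyl)-5,6,7-trimethoxy-2H-chromene-3-carboxylate
Conditions: BnBr, K2CO3, DMF, rt
Reagents that add atoms: benzyl bromide, BrCc1ccccc1
Why: SN2 O-alkylation of the carboxylate; the C2 hydrogen is only cross-conjugated to the ester, so carbonate cannot epimerise it, and the benzyl ester lets the extra carbon leave later together with the ring B protecting group.

Step 6
Reactants: 8 benzyl (2R)-2-(4-benzyloxy-3-methoxyphenyl)-5,6,7-trimethoxy-2H-chromene-3-carboxylate
Product: 10 benzyl (2S)-2-(4-benzyloxy-3-methoxyphenyl)-4-hydroxy-5,6,7-trimethoxychromane-3-carboxylate (C3 and C4 as formed), via C4 pinacol boronate 9 (not isolated)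
Conditions: B2pin2, CuCl (5 mol%), DPEphos (5 mol%), NaOt-Bu (10 mol%), BnOH (3 equiv), THF, rt; then NaBO3·4H2O, THF/H2O, rt
Reagents that add atoms: sodium perborate, [Na+].[O-]OB=O (the C4 oxygen); bis(pinacolato)diboron, CC1(C)OB(OC1(C)C)B1OC(C)(C)C(C)(C)O1 (the boryl group of 9, removed again in the oxidation)
Why: Copper-catalysed conjugate borylation of an unsaturated ester puts boron on the beta carbon C4, and perborate oxidises the C–B bond with retention; benzyl alcohol as proton source quenches the C3 copper enolate before it can expel O1 and makes any alkoxide exchange at the ester degenerate. The configurations at C3 and C4 do not matter, since both centres are erased in steps 7 and 8.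

Step 7
Reactants: 10 benzyl (2S)-2-(4-benzyloxy-3-methoxyphenyl)-4-hydroxy-5,6,7-trimethoxychromane-3-carboxylate
Product: 11 benzyl (2S)-2-(4-benzyloxy-3-methoxyphenyl)-5,6,7-trimethoxy-4-oxochromane-3-carboxylate
Conditions: Dess–Martin periodinane, NaHCO3 (solid), CH2Cl2, 0 °C to rt; used without chromatography
Reagents that add atoms: none
Why: Dess–Martin oxidation of a secondary benzylic alcohol to the beta-keto ester; the solid bicarbonate takes up acetic acid so that the electron-rich benzylic C4–OH does not ionise, and it is too weak and insoluble to trigger ring opening of 11. 3-Alkoxycarbonyl flavanones are known to hold their C2 configuration in the absence of soluble base.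

Step 8
Reactants: 11 benzyl (2S)-2-(4-benzyloxy-3-methoxyphenyl)-5,6,7-trimethoxy-4-oxochromane-3-carboxylate
Product: 13 agecorynin E [(2S)-2-(4-hydroxy-3-methoxyphenyl)-5,6,7-trimethoxychroman-4-one], via beta-keto acid 12 (not isolated)
Conditions: H2 (1 atm), 10% Pd/C, EtOAc, rt; filter, then 45 °C
Reagents that add atoms: none
Why: Hydrogenolysis cleaves the benzyl ester and the aryl benzyl ether, and keto acid 12 decarboxylates through a six-membered cyclic transition state to the enol of the flavanone; the medium is neutral, so no retro-oxa-Michael pathway opens and C2 is kept. Primary benzyl groups are cleaved much faster than the ring-bound C2–O1 bond.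

## Compound list

1 | 3,4,5-trimethoxyphenol | COc1cc(O)cc(OC)c1OC | starting material
2 | 6-hydroxy-2,3,4-trimethoxybenzaldehyde | O=Cc1c(O)cc(OC)c(OC)c1OC | intermediate
3 | (E)-3-(4-hydroxy-3-methoxyphenyl)prop-2-enal (coniferyl aldehyde) | COc1cc(/C=C/C=O)ccc1O | starting material
4 | (E)-3-(4-benzyloxy-3-methoxyphenyl)prop-2-enal | COc1cc(/C=C/C=O)ccc1OCc1ccccc1 | intermediate
5 | 6-{[(1S,2E)-1-(4-benzyloxy-3-methoxyphenyl)-3-{(2S)-2-[diphenyl(trimethylsilyloxy)methyl]pyrrolidin-1-yl}prop-2-en-1-yl]oxy}-2,3,4-trimethoxybenzaldehyde | COc1cc([C@@H](Oc2cc(OC)c(OC)c(OC)c2C=O)/C=C/N2CCC[C@H]2C(c2ccccc2)(c2ccccc2)O[Si](C)(C)C)ccc1OCc1ccccc1 | intermediate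
6 | (2R)-2-(4-benzyloxy-3-methoxyphenyl)-5,6,7-trimethoxy-2H-chromene-3-carbaldehyde | COc1cc([C@@H]2C(C=O)=Cc3c(cc(OC)c(OC)c3OC)O2)ccc1OCc1ccccc1 | intermediate
7 | (2R)-2-(4-benzyloxy-3-methoxyphenyl)-5,6,7-trimethoxy-2H-chromene-3-carboxylic acid | COc1cc([C@@H]2C(C(=O)O)=Cc3c(cc(OC)c(OC)c3OC)O2)ccc1OCc1ccccc1 | intermediate
8 | benzyl (2R)-2-(4-benzyloxy-3-methoxyphenyl)-5,6,7-trimethoxy-2H-chromene-3-carboxylate | COc1cc([C@@H]2C(C(=O)OCc3ccccc3)=Cc3c(cc(OC)c(OC)c3OC)O2)ccc1OCc1ccccc1 | intermediate
9 | benzyl (2S)-2-(4-benzyloxy-3-methoxyphenyl)-5,6,7-trimethoxy-4-(4,4,5,5-tetramethyl-1,3,2-dioxaborolan-2-yl)chromane-3-carboxylate (C3, C4 as formed) | COc1cc([C@@H]2C(C(=O)OCc3ccccc3)C(B3OC(C)(C)C(C)(C)O3)c3c(cc(OC)c(OC)c3OC)O2)ccc1OCc1ccccc1 | intermediate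
10 | benzyl (2S)-2-(4-benzyloxy-3-methoxyphenyl)-4-hydroxy-5,6,7-trimethoxychromane-3-carboxylate (C3, C4 as formed) | COc1cc([C@@H]2C(C(=O)OCc3ccccc3)C(O)c3c(cc(OC)c(OC)c3OC)O2)ccc1OCc1ccccc1 | intermediate
11 | benzyl (2S)-2-(4-benzyloxy-3-methoxyphenyl)-5,6,7-trimethoxy-4-oxochromane-3-carboxylate (C3 epimers, enolisable) | COc1cc([C@@H]2C(C(=O)OCc3ccccc3)C(=O)c3c(cc(OC)c(OC)c3OC)O2)ccc1OCc1ccccc1 | intermediate
12 | (2S)-2-(4-hydroxy-3-methoxyphenyl)-5,6,7-trimethoxy-4-oxochromane-3-carboxylic acid | COc1cc([C@@H]2C(C(=O)O)C(=O)c3c(cc(OC)c(OC)c3OC)O2)ccc1O | intermediate
13 | agecorynin E, (2S)-2-(4-hydroxy-3-methoxyphenyl)-5,6,7-trimethoxychroman-4-one | COc1cc([C@@H]2CC(=O)c3c(cc(OC)c(OC)c3OC)O2)ccc1O | target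

## Step count and least certain steps

Total step count: 8. Longest linear sequence: 7 steps (steps 1, 3, 4, 5, 6, 7, 8 from 1); the branch from 3 to 4 is one step.

**Step 3 (key step).**
- What may go wrong: the oxa-Michael adduct may revert faster than its enamine attacks the aldehyde of 2, which is hindered, hydrogen-bonded and deactivated by three oxygen donors. The donor-substituted enal 4 also forms a less electrophilic iminium ion. The outcome would be low conversion, or erosion of enantiomeric purity by an amine-free, acid- or base-promoted racemic pathway.
- Fallback: ring C is built first and ring B is attached last. The fallback sets out from 1 and comes back at 13. Friedel–Crafts acetylation of 1 (AcOH, BF3·OEt2, heat) should give 1-(6-hydroxy-2,3,4-trimethoxyphenyl)ethanone F1. Condensation with N,N-dimethylformamide dimethyl acetal gives the enaminone (E)-3-(dimethylamino)-1-(6-hydroxy-2,3,4-trimethoxyphenyl)prop-2-en-1-one F2. Acid closes it, with loss of dimethylamine, to 5,6,7-trimethoxy-4H-chromen-4-one F3. Asymmetric conjugate addition of (4-benzyloxy-3-methoxyphenyl)boronic acid, catalysed by Pd(OCOCF3)2 and the enantiomer of a tert-butyl pyridine-oxazoline ligand that delivers the 2S product, should give (2S)-2-(4-benzyloxy-3-methoxyphenyl)-5,6,7-trimethoxychroman-4-one F4. Hydrogenolysis as in step 8 leads to 13.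

**Step 6.**
- What may go wrong: after boron adds to C4, the C3 copper enolate has O1 in the beta position, and beta-elimination of the aryloxide would open ring C irreversibly and destroy C2. The enoate is also trisubstituted and carries a donor-rich aryl group on C4, so conversion may be slow.
- Fallback: the formyl carbon is removed before C4 is oxidised, so no C3 carbanion is formed. The fallback sets out from 6 and comes back at 13. Tsuji–Wilkinson decarbonylation with stoichiometric RhCl(PPh3)3 in warm toluene should give (2S)-2-(4-benzyloxy-3-methoxyphenyl)-5,6,7-trimethoxy-2H-chromene F5. Mukaiyama hydration (Co(acac)2, PhSiH3, O2) delivers hydrogen to C3 and oxygen to the benzylic radical at C4, giving (2S)-2-(4-benzyloxy-3-methoxyphenyl)-5,6,7-trimethoxychroman-4-ol F6. Dess–Martin oxidation gives (2S)-2-(4-benzyloxy-3-methoxyphenyl)-5,6,7-trimethoxychroman-4-one F4, and hydrogenolysis as in step 8 gives 13.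

**Step 7.**
- What may go wrong: acid-promoted ionisation at the very electron-rich benzylic C4 of 10 (loss of water back to 8), or partial loss of configuration at C2 by reversible ring opening of the beta-keto ester during work-up or storage.
- Fallback: the acid is unmasked before the oxidation, so the 1,3-dicarbonyl stage exists only as a short-lived keto acid. The fallback sets out from 10 and comes back at 13. Hydrogenolysis over Pd/C poisoned with 2,2'-bipyridyl cleaves the benzyl ester but spares the phenolic benzyl ether, giving (2S)-2-(4-benzyloxy-3-methoxyphenyl)-4-hydroxy-5,6,7-trimethoxychromane-3-carboxylic acid F7. Dess–Martin oxidation gives (2S)-2-(4-benzyloxy-3-methoxyphenyl)-5,6,7-trimethoxy-4-oxochromane-3-carboxylic acid F8, which decarboxylates in the flask to (2S)-2-(4-benzyloxy-3-methoxyphenyl)-5,6,7-trimethoxychroman-4-one F4. Hydrogenolysis as in step 8 gives 13.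

**Step 4.**
- What may go wrong: electrophilic chlorination at C8 of ring A by hypochlorous acid if scavenging is incomplete.
- Fallback: the chlorite oxidation is replaced by a carbene-catalysed oxidative esterification. The fallback sets out from 6 and comes back at 8. A triazolium-derived N-heterocyclic carbene with catalytic DBU, benzyl alcohol and 3,3',5,5'-tetra-tert-butyldiphenoquinone as oxidant converts the enal through its acyl azolium ion directly into benzyl ester 8. No chlorine species is present and step 5 is skipped.

## Further compounds

F1 | step 3 | 1-(6-hydroxy-2,3,4-trimethoxyphenyl)ethanone | CC(=O)c1c(O)cc(OC)c(OC)c1OC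
F2 | step 3 | (E)-3-(dimethylamino)-1-(6-hydroxy-2,3,4-trimethoxyphenyl)prop-2-en-1-one | CN(C)/C=C/C(=O)c1c(O)cc(OC)c(OC)c1OC
F3 | step 3 | 5,6,7-trimethoxy-4H-chromen-4-one | COc1cc2occc(=O)c2c(OC)c1OC
F4 | step 3 | (2S)-2-(4-benzyloxy-3-methoxyphenyl)-5,6,7-trimethoxychroman-4-one | COc1cc([C@@H]2CC(=O)c3c(cc(OC)c(OC)c3OC)O2)ccc1OCc1ccccc1
F5 | step 6 | (2S)-2-(4-benzyloxy-3-methoxyphenyl)-5,6,7-trimethoxy-2H-chromene | COc1cc([C@@H]2C=Cc3c(cc(OC)c(OC)c3OC)O2)ccc1OCc1ccccc1
F6 | step 6 | (2S)-2-(4-benzyloxy-3-methoxyphenyl)-5,6,7-trimethoxychroman-4-ol (C4 as formed) | COc1cc([C@@H]2CC(O)c3c(cc(OC)c(OC)c3OC)O2)ccc1OCc1ccccc1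
F7 | step 7 | (2S)-2-(4-benzyloxy-3-methoxyphenyl)-4-hydroxy-5,6,7-trimethoxychromane-3-carboxylic acid (C3, C4 as formed) | COc1cc([C@@H]2C(C(=O)O)C(O)c3c(cc(OC)c(OC)c3OC)O2)ccc1OCc1ccccc1
F8 | step 7 | (2S)-2-(4-benzyloxy-3-methoxyphenyl)-5,6,7-trimethoxy-4-oxochromane-3-carboxylic acid | COc1cc([C@@H]2C(C(=O)O)C(=O)c3c(cc(OC)c(OC)c3OC)O2)ccc1OCc1ccccc1
F0 | step 4 | none | none
A1 | alternative 1 | (3S)-3-(4-acetoxy-3-methoxyphenyl)-3-(3,4,5-trimethoxyphenoxy)propanoic acid | COc1cc([C@@H](Oc2cc(OC)c(OC)c(OC)c2)CC(=O)O)ccc1OC(C)=O
A2 | alternative 1 | (2S)-2-(4-acetoxy-3-methoxyphenyl)-5,6,7-trimethoxychroman-4-one | COc1cc([C@@H]2CC(=O)c3c(cc(OC)c(OC)c3OC)O2)ccc1OC(C)=O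
A3 | alternative 2 | methyl 4-[(2S)-2-(4-benzyloxy-3-methoxyphenyl)-4-oxo-3,4-dihydro-2H-pyran-6-yl]-2-methoxy-3-oxobutanoate | COC(=O)C(OC)C(=O)CC1=CC(=O)C[C@@H](c2ccc(OCc3ccccc3)c(OC)c2)O1
A4 | alternative 2 | (2S)-2-(4-benzyloxy-3-methoxyphenyl)-5,7-dihydroxy-6-methoxychroman-4-one | COc1cc([C@@H]2CC(=O)c3c(cc(O)c(OC)c3O)O2)ccc1OCc1ccccc1
A5 | alternative 3 | (1R,3S)-3-(4-benzyloxy-3-methoxyphenyl)-1-(6-bromo-2,3,4-trimethoxyphenyl)propane-1,3-diol | COc1cc([C@@H](O)C[C@@H](O)c2c(Br)cc(OC)c(OC)c2OC)ccc1OCc1ccccc1
A6 | alternative 3 | (2S,4R)-2-(4-benzyloxy-3-methoxyphenyl)-5,6,7-trimethoxychroman-4-ol | COc1cc([C@@H]2C[C@@H](O)c3c(cc(OC)c(OC)c3OC)O2)ccc1OCc1ccccc1
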